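**Assumption:** the target, 2,3,4,6-tetrabromo-1H-indole, has no stereocentre and is achiral, so no enantiomer has to be chosen. 2,4-Dibromo-6-nitroaniline and trimethylsilylacetylene are taken as commercial.

## Retrosynthetic overview

1. Target 10 comes from N-desulfonylation of the N-phenylsulfonyl tetrabromoindole 9.
2. 9 comes from bromoalkyne 8 by a bromonium-triggered 5-endo-dig sulfonamidocyclization (the new step), which forms N1–C2 and C3–Br and closes the pyrrole ring (ring B).
3. 8 comes from silylalkyne 7 by bromodesilylation; 7 comes from nitroarene 5 by reduction and N-sulfonylation.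
4. 5 comes from a site-selective Sonogashira coupling of aryl iodide 3 with trimethylsilylacetylene 4; 3 comes from iododediazoniation of aniline 1.
5. Ring order: the benzene ring (ring A) is bought with the C4 and C6 bromines in place; ring B is closed in step 6.

## Route

Step 1
Reactants: 1 2,4-dibromo-6-nitroaniline
Product: 3 1,5-dibromo-2-iodo-3-nitrobenzene, via arenediazonium hydrogen sulfate 2 (not isolated)
Conditions: NaNO2, conc. H2SO4/AcOH, 0–5 °C; then KI, H2O, 0 °C to rt
Reagents that add atoms: potassium iodide, [K+].[I-] (iodine of 3); sodium nitrite, [Na+].[O-]N=O (supplies only the second nitrogen of 2, which leaves as N2)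
Why: Diazotization of this weakly basic aniline with nitrosylsulfuric acid followed by copper-free iododediazoniation (Sandmeyer-type reaction) replaces NH2 by I at the carbon flanked by Br and NO2; no stereocentre is formed.

Step 2
Reactants: 3 1,5-dibromo-2-iodo-3-nitrobenzene; 4 trimethylsilylacetylene
Product: 5 [(2,4-dibromo-6-nitrophenyl)ethynyl]trimethylsilane
Conditions: PdCl2(PPh3)2 (2 mol %), CuI (4 mol %), Et3N, THF, rt
Reagents that add atoms: none
Why: Sonogashira coupling; zerovalent palladium inserts into the C–I bond (activated by the ortho nitro group) far faster than into either C–Br bond at room temperature, so only the iodide couples.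

Step 3
Reactants: 5 [(2,4-dibromo-6-nitrophenyl)ethynyl]trimethylsilane
Product: 6 3,5-dibromo-2-[(trimethylsilyl)ethynyl]aniline
Conditions: Fe powder, AcOH/EtOH (1:4), 60 °C
Reagents that add atoms: none
Why: Béchamp-type dissolving-metal reduction of the nitro group leaves the aryl bromides and the silylalkyne untouched.

Step 4
Reactants: 6 3,5-dibromo-2-[(trimethylsilyl)ethynyl]aniline
Product: 7 N-{3,5-dibromo-2-[(trimethylsilyl)ethynyl]phenyl}benzenesulfonamide
Conditions: PhSO2Cl (1.2 equiv), pyridine, DMAP (cat.), 50 °C
Reagents that add atoms: benzenesulfonyl chloride, O=S(=O)(Cl)c1ccccc1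
Why: N-sulfonylation of the aniline; the sulfonyl group deactivates the ring toward NBS in steps 5 and 6, makes N–H acidic for the cyclization, and has no benzylic C–H that NBS could attack.

Step 5
Reactants: 7 N-{3,5-dibromo-2-[(trimethylsilyl)ethynyl]phenyl}benzenesulfonamide
Product: 8 N-[3,5-dibromo-2-(bromoethynyl)phenyl]benzenesulfonamide
Conditions: NBS (1.1 equiv), AgNO3 (10 mol %), acetone, rt, dark
Reagents that add atoms: N-bromosuccinimide, O=C1CCC(=O)N1Br
Why: Silver-catalysed bromodesilylation of an alkynylsilane; AgNO3 turns the C–Si bond into a silver acetylide that NBS brominates at carbon, while the sulfonamide-deactivated arene is not brominated.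

Step 6
Reactants: 8 N-[3,5-dibromo-2-(bromoethynyl)phenyl]benzenesulfonamide
Product: 9 2,3,4,6-tetrabromo-1-(phenylsulfonyl)-1H-indole
Conditions: NBS (1.1 equiv), Ph3P=S (10 mol %), 4 Å MS, CH2Cl2, −20 °C to rt, dark
Reagents that add atoms: N-bromosuccinimide, O=C1CCC(=O)N1Br
Why: Proposed new method: bromonium-triggered 5-endo-dig sulfonamidocyclization of a 1-bromoalkyne. Ph3P=S takes Br+ from NBS to give the ion pair [Ph3P–S–Br]+ succinimide−; the succinimide anion deprotonates the acidic sulfonamide and the bromosulfonium-type cation delivers Br+ to the in-plane π bond of the alkyne, anti to nitrogen. That π bond is conjugated only with a lone pair of the alkynyl bromine, so positive charge builds on the bromine-bearing carbon and nitrogen closes there (N1–C2, ring B), placing the new bromine on C3 and keeping the original one on C2; 4-exo attack at the other carbon is geometrically excluded. The closest known reaction type is the iodo- or bromocyclization of N-sulfonyl-2-(aryl- or alkylethynyl)anilines to 3-haloindoles, here extended to a haloalkyne; no stereocentre is formed.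

Step 7
Reactants: 9 2,3,4,6-tetrabromo-1-(phenylsulfonyl)-1H-indole
Product: 10 2,3,4,6-tetrabromo-1H-indole
Conditions: KOH (3 equiv), THF/H2O (3:1), 40 °C, dark; then aq. NH4Cl
Reagents that add atoms: none
Why: Sulfonamide hydrolysis by attack of hydroxide at sulfur, easy because the tetrabromoindolide is a stabilized leaving group; an alcohol-free medium avoids forming an alkyl sulfonate that could N-alkylate the product, and the C–Br bonds are inert to aqueous base at 40 °C.

## Compound list

1 | 2,4-dibromo-6-nitroaniline | Nc1c(Br)cc(Br)cc1[N+](=O)[O-] | starting material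
2 | 2,4-dibromo-6-nitrobenzenediazonium hydrogen sulfate | N#[N+]c1c(Br)cc(Br)cc1[N+](=O)[O-].OS(=O)(=O)[O-] | intermediate (not isolated)
3 | 1,5-dibromo-2-iodo-3-nitrobenzene | Ic1c(Br)cc(Br)cc1[N+](=O)[O-] | intermediate
4 | trimethylsilylacetylene (ethynyltrimethylsilane) | C#C[Si](C)(C)C | starting material
5 | [(2,4-dibromo-6-nitrophenyl)ethynyl]trimethylsilane | C[Si](C)(C)C#Cc1c(Br)cc(Br)cc1[N+](=O)[O-] | intermediate
6 | 3,5-dibromo-2-[(trimethylsilyl)ethynyl]aniline | C[Si](C)(C)C#Cc1c(Br)cc(Br)cc1N | intermediate
7 | N-{3,5-dibromo-2-[(trimethylsilyl)ethynyl]phenyl}benzenesulfonamide | O=S(=O)(Nc1cc(Br)cc(Br)c1C#C[Si](C)(C)C)c1ccccc1 | intermediate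
8 | N-[3,5-dibromo-2-(bromoethynyl)phenyl]benzenesulfonamide | O=S(=O)(Nc1cc(Br)cc(Br)c1C#CBr)c1ccccc1 | intermediate
9 | 2,3,4,6-tetrabromo-1-(phenylsulfonyl)-1H-indole | O=S(=O)(c1ccccc1)n1c(Br)c(Br)c2c(Br)cc(Br)cc12 | intermediate
10 | 2,3,4,6-tetrabromo-1H-indole | Brc1cc(Br)c2c(Br)c(Br)[nH]c2c1 | target

## Summary

Total step count: 7. Longest linear sequence: 7 steps (1 to 10).

## Steps most likely to fail and fallbacks

**Step 6 (proposed new step).** Transfer of Br+ to the electron-poor bromoalkyne next to the future peri bromine may be slow. N-bromination or capture of the vinyl cation by adventitious water could compete. The fallback uses known chemistry only; it sets out from 6 and comes back at 10. Compound 6 is treated with KOt-Bu in NMP at rt, a base-mediated 5-endo-dig hydroamination of a 2-alkynylaniline in which the silyl group is lost, to give 4,6-dibromo-1H-indole F1. Electrophilic bromination at C3 with NBS (1 equiv) in DMF at 0 °C gives 3,4,6-tribromo-1H-indole F2. A second equivalent of NBS on silica gel in CH2Cl2 in the dark brominates C2 of the 3-bromoindole and gives 10 directly, without 7, 8 and 9.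

**Step 5.** AgNO3 may catalyse hydroamination of the sulfonamide onto the alkyne, or the acidic N–H may be brominated, before the bromoalkyne is formed. The fallback installs the bromoalkyne before any nucleophilic nitrogen exists; it sets out from 5 and comes back at 8. Compound 5 is bromodesilylated with NBS and AgNO3 (10 mol %) in acetone to give 1,5-dibromo-2-(bromoethynyl)-3-nitrobenzene F3. The nitro group is reduced with SnCl2·2H2O in EtOAc at 50 °C to give 3,5-dibromo-2-(bromoethynyl)aniline F4. Sulfonylation with PhSO2Cl in pyridine at rt then gives 8.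

**Step 7.** Hydroxide may attack C2 of the 2-bromo-N-sulfonylindole, or the light- and base-sensitive product may degrade during hydrolysis. The fallback replaces attack at sulfur by a fluoride-triggered fragmentation of a different N-group; it sets out from 6 and comes back at 10. Compound 6 is sulfonylated with 2-(trimethylsilyl)ethanesulfonyl chloride in pyridine to give N-{3,5-dibromo-2-[(trimethylsilyl)ethynyl]phenyl}-2-(trimethylsilyl)ethanesulfonamide F5. Bromodesilylation of the alkyne with NBS and AgNO3 (10 mol %) gives N-[3,5-dibromo-2-(bromoethynyl)phenyl]-2-(trimethylsilyl)ethanesulfonamide F6. The cyclization conditions of step 6 give 2,3,4,6-tetrabromo-1-{[2-(trimethylsilyl)ethyl]sulfonyl}-1H-indole F7. TBAF in THF at rt attacks the silicon of the ethyl chain, and β-elimination releases the indole nitrogen under neutral, non-nucleophilic conditions to give 10.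

## Further compounds

F1 | step 6 | 4,6-dibromo-1H-indole | Brc1cc(Br)c2cc[nH]c2c1
F2 | step 6 | 3,4,6-tribromo-1H-indole | Brc1cc(Br)c2c(Br)c[nH]c2c1
F3 | step 5 | 1,5-dibromo-2-(bromoethynyl)-3-nitrobenzene | BrC#Cc1c(Br)cc(Br)cc1[N+](=O)[O-]
F4 | step 5 | 3,5-dibromo-2-(bromoethynyl)aniline | Nc1cc(Br)cc(Br)c1C#CBr
F5 | step 7 | N-{3,5-dibromo-2-[(trimethylsilyl)ethynyl]phenyl}-2-(trimethylsilyl)ethanesulfonamide | C[Si](C)(C)CCS(=O)(=O)Nc1cc(Br)cc(Br)c1C#C[Si](C)(C)C
F6 | step 7 | N-[3,5-dibromo-2-(bromoethynyl)phenyl]-2-(trimethylsilyl)ethanesulfonamide | C[Si](C)(C)CCS(=O)(=O)Nc1cc(Br)cc(Br)c1C#CBr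
F7 | step 7 | 2,3,4,6-tetrabromo-1-{[2-(trimethylsilyl)ethyl]sulfonyl}-1H-indole | C[Si](C)(C)CCS(=O)(=O)n1c(Br)c(Br)c2c(Br)cc(Br)cc12
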